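**Strategy**

The synthesis rests on cutting ring B at its C1–C2 and C5–C6 bonds. One Diels–Alder benzannulation between benzyl hex-2-ynoate and a vinylketene silyl acetal makes both bonds, closes ring B and aromatises it. The step exploits the substitution pattern of ring B: C1 carboxyl, C2 hydroxyl, C4 ester oxygen, C6 propyl. The ketene-acetal carbon becomes C2–OH, the diene carbon that already carries the ring-A aroyloxy group becomes C4, and the alkyne carbons become C1 and C6, so no choice between two phenols arises. The diene is the silyl dienolate of the O-aroyl enol of benzyl acetoacetate; a final hydrogenolysis frees the acid.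

Key step: step 7

Remark: the target has no stereocentre and no stereogenic double bond, so it is one achiral compound and no stereocontrol is needed. The double-bond geometry of enol ester 8 and of the ketene acetal in 9 and 10 is erased later and is not controlled.

**Route**

Step 1
Reactants: 1 5-propylbenzene-1,3-diol (divarinol)
Product: 2 1,3-dimethoxy-5-propylbenzene
Conditions: MeI, K2CO3, acetone, reflux
Reagents that add atoms: iodomethane, CI
Why: Williamson ether synthesis: the two phenoxides formed by carbonate are O-methylated by iodomethane, and the weak base in acetone should keep C-alkylation of the ring negligible.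

Step 2
Reactants: 2 1,3-dimethoxy-5-propylbenzene
Product: 4 2,4-dimethoxy-6-propylbenzaldehyde, via iminium chloride 3 (not isolated)
Conditions: POCl3, DMF, 0 → 70 °C; then H2O, 0 °C → rt
Reagents that add atoms: N,N-dimethylformamide, CN(C)C=O; water, O
Why: Vilsmeier–Haack formylation: the chloroiminium electrophile should attack the ring carbon flanked by propyl and methoxy (para to the second methoxy) in preference to the more congested carbon between the two methoxy groups, as is usual for 5-alkylresorcinol dimethyl ethers, and water hydrolyses iminium salt 3 to the aldehyde.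

Step 3
Reactants: 4 2,4-dimethoxy-6-propylbenzaldehyde
Product: 5 2,4-dimethoxy-6-propylbenzoic acid
Conditions: NaClO2, NaH2PO4, 2-methylbut-2-ene, t-BuOH/H2O, rt
Reagents that add atoms: sodium chlorite, [Na+].[O-]Cl=O
Why: Pinnick oxidation: chlorous acid converts the aldehyde into the acid, and 2-methylbut-2-ene traps the hypochlorous acid that would otherwise chlorinate the electron-rich ring.

Step 4
Reactants: 5 2,4-dimethoxy-6-propylbenzoic acid; 6 benzyl 3-oxobutanoate (benzyl acetoacetate)
Product: 8 benzyl 3-[(2,4-dimethoxy-6-propylbenzoyl)oxy]but-2-enoate, via acid chloride 7 (not isolated)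
Conditions: (COCl)2, cat. DMF, CH2Cl2, 0 °C → rt, evaporate; then 6, Et3N, CH2Cl2, 0 °C → rt
Reagents that add atoms: none
Why: Acid chloride formation followed by O-acylation of the β-keto ester enolate (enol ester synthesis): a metal-free ammonium enolate and a hindered, acylium-like aroyl chloride should react at the hard enolate oxygen, the normal outcome of amine-mediated acylation of acetoacetates as opposed to magnesium-mediated C-acylation.

Step 5
Reactants: 8 benzyl 3-[(2,4-dimethoxy-6-propylbenzoyl)oxy]but-2-enoate
Product: 10 4-(benzyloxy)-4-[(tert-butyldimethylsilyl)oxy]buta-1,3-dien-2-yl 2,4-dimethoxy-6-propylbenzoate, via lithium dienolate 9 (not isolated)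
Conditions: TBSCl, DMPU, THF, −78 °C, LDA (1.05 equiv) added last; cold pentane/aq. NaHCO3 partition, used crude
Reagents that add atoms: tert-butyldimethylsilyl chloride, CC(C)(C)[Si](C)(C)Cl
Why: Kinetic γ-deprotonation of a 3-oxygenated but-2-enoate and O-silylation of the extended enolate, the standard way to vinylketene silyl acetals: the silyl chloride is present before the base so that dienolate 9 is trapped at −78 °C before it can expel the aroate, one equivalent of base leaves the less acidic benzylic CH2 of the propyl group alone, and the two ortho substituents shield the aroyl carbonyl from the amide.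

Step 6
Reactants: 11 hex-2-ynoic acid
Product: 12 benzyl hex-2-ynoate
Conditions: BnBr, KHCO3, DMF, rt
Reagents that add atoms: benzyl bromide, BrCc1ccccc1
Why: Carboxylate O-alkylation (SN2) with benzyl bromide under hydrogencarbonate, which is too weak a base to isomerise the ynoate to the allenoate.

Step 7
Reactants: 10 4-(benzyloxy)-4-[(tert-butyldimethylsilyl)oxy]buta-1,3-dien-2-yl 2,4-dimethoxy-6-propylbenzoate; 12 benzyl hex-2-ynoate
Product: 15 benzyl 4-[(2,4-dimethoxy-6-propylbenzoyl)oxy]-2-hydroxy-6-propylbenzoate, via cyclohexa-1,4-diene cycloadduct 13 (not isolated), via aryl silyl ether 14 (not isolated)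
Conditions: 12 (3 equiv), toluene (concentrated), 140 °C, sealed tube; then KHF2, MeOH, rt
Reagents that add atoms: none
Why: Proposed new method: a thermal, asynchronous normal-demand [4+2] cycloaddition in which the CH2 terminus of 10 (the most nucleophilic carbon, because the 1,1-dioxygenated terminus and the 3-acyloxy group polarise the diene in the same direction) bonds to the β-carbon of ynoate 12 while the ketene-acetal carbon bonds to the α-carbon, giving cyclohexa-1,4-diene 13, which should aromatise by 1,4-loss of benzyl alcohol to silyl ether 14 and is then desilylated by bifluoride to 15. The closest known reaction type is the Diels–Alder benzannulation of 3-silyloxy-1,1-dioxygenated butadienes with acetylenic esters, and 2-acyloxybuta-1,3-dienes are established Diels–Alder dienes; new here is an acyloxy donor at C3 of a vinylketene acetal. Ring B is closed by intermolecular [4+2] cycloaddition that forms its C1–C2 and C5–C6 bonds, followed by eliminative aromatisation. No stereocentre remains, since the single ketal centre of 13 is destroyed on aromatisation. The step needs regioselectivity (hydroxyl ortho and aroyloxy para to the ester carbon), which the matched polarisation of diene and ynoate secures, and survival of the depside ester, which its two ortho substituents and the base-free fluoride work-up secure; because both ester groups are benzyl, loss of the silyloxy instead of the benzyloxy group from 13, or any ester exchange, gives material that step 8 converges on the target.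

Step 8
Reactants: 15 benzyl 4-[(2,4-dimethoxy-6-propylbenzoyl)oxy]-2-hydroxy-6-propylbenzoate
Product: 16 4-[(2,4-dimethoxy-6-propylbenzoyl)oxy]-2-hydroxy-6-propylbenzoic acid (target)
Conditions: H2 (1 atm), 10% Pd/C, EtOAc, rt
Reagents that add atoms: none
Why: Catalytic hydrogenolysis of the benzyl ester under neutral conditions at room temperature, which leaves the aryl ester, the methyl ethers and both rings untouched and avoids the decarboxylation that heat or acid can cause in 2-hydroxy-6-alkylbenzoic acids.

**Compound list**

1 | 5-propylbenzene-1,3-diol (divarinol) | CCCc1cc(O)cc(O)c1 | starting material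
2 | 1,3-dimethoxy-5-propylbenzene | CCCc1cc(OC)cc(OC)c1 | intermediate
3 | N-[(2,4-dimethoxy-6-propylphenyl)methylidene]-N-methylmethanaminium chloride | CCCc1cc(OC)cc(OC)c1C=[N+](C)C.[Cl-] | intermediate (not isolated)
4 | 2,4-dimethoxy-6-propylbenzaldehyde | CCCc1cc(OC)cc(OC)c1C=O | intermediate
5 | 2,4-dimethoxy-6-propylbenzoic acid | CCCc1cc(OC)cc(OC)c1C(=O)O | intermediate
6 | benzyl 3-oxobutanoate (benzyl acetoacetate) | CC(=O)CC(=O)OCc1ccccc1 | starting material
7 | 2,4-dimethoxy-6-propylbenzoyl chloride | CCCc1cc(OC)cc(OC)c1C(Cl)=O | intermediate (not isolated)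
8 | benzyl 3-[(2,4-dimethoxy-6-propylbenzoyl)oxy]but-2-enoate (E/Z mixture, geometry not controlled) | CC(OC(=O)c1c(CCC)cc(OC)cc1OC)=CC(=O)OCc1ccccc1 | intermediate
9 | lithium 1-(benzyloxy)-3-[(2,4-dimethoxy-6-propylbenzoyl)oxy]buta-1,3-dien-1-olate | [Li]OC(OCc1ccccc1)=CC(=C)OC(=O)c1c(CCC)cc(OC)cc1OC | intermediate (not isolated)
10 | 4-(benzyloxy)-4-[(tert-butyldimethylsilyl)oxy]buta-1,3-dien-2-yl 2,4-dimethoxy-6-propylbenzoate (ketene-acetal geometry not controlled) | C=C(OC(=O)c1c(CCC)cc(OC)cc1OC)C=C(OCc1ccccc1)O[Si](C)(C)C(C)(C)C | intermediate
11 | hex-2-ynoic acid | CCCC#CC(=O)O | starting material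
12 | benzyl hex-2-ynoate | CCCC#CC(=O)OCc1ccccc1 | intermediate
13 | benzyl 6-(benzyloxy)-6-[(tert-butyldimethylsilyl)oxy]-4-[(2,4-dimethoxy-6-propylbenzoyl)oxy]-2-propylcyclohexa-1,4-diene-1-carboxylate (racemic at C6) | CCCC1=C(C(=O)OCc2ccccc2)C(OCc2ccccc2)(O[Si](C)(C)C(C)(C)C)C=C(OC(=O)c2c(CCC)cc(OC)cc2OC)C1 | intermediate (not isolated)
14 | benzyl 2-[(tert-butyldimethylsilyl)oxy]-4-[(2,4-dimethoxy-6-propylbenzoyl)oxy]-6-propylbenzoate | CCCc1cc(OC(=O)c2c(CCC)cc(OC)cc2OC)cc(O[Si](C)(C)C(C)(C)C)c1C(=O)OCc1ccccc1 | intermediate (not isolated)
15 | benzyl 4-[(2,4-dimethoxy-6-propylbenzoyl)oxy]-2-hydroxy-6-propylbenzoate | CCCc1cc(OC(=O)c2c(CCC)cc(OC)cc2OC)cc(O)c1C(=O)OCc1ccccc1 | intermediate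
16 | 4-[(2,4-dimethoxy-6-propylbenzoyl)oxy]-2-hydroxy-6-propylbenzoic acid | CCCc1cc(OC(=O)c2c(CCC)cc(OC)cc2OC)cc(O)c1C(=O)O | target

**Step count**

Total steps: 8. Longest linear sequence: 7 steps (steps 1, 2, 3, 4, 5, 7, 8).

**Steps most likely to fail**

1. Step 7 (proposed new method). The acyloxy group is a weaker donor than a silyloxy group. Cycloaddition to the β-alkyl ynoate may therefore be slower than thermal degradation of the silyl ketene acetal by silyl or acyl migration or by adventitious hydrolysis, so that the diene is consumed without ring formation. Fallback by known chemistry, setting out from 1 and returning at 15: Kolbe–Schmitt-type ortho-carboxylation of divarinol 1 with methyl magnesium carbonate (DMF, 120 °C, then aq. HCl) should give 2,4-dihydroxy-6-propylbenzoic acid F1. Alkylation of its carboxylate (BnBr, KHCO3, DMF, rt) should give benzyl 2,4-dihydroxy-6-propylbenzoate F2. The 4-hydroxyl, which unlike the 2-hydroxyl is not hydrogen-bonded to the ester carbonyl, is then acylated with acid chloride 7 (K2CO3, acetone, rt) to give 15, and the route resumes at step 8.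

2. Step 5. The extended enolate may expel the aroate before it is silylated, the amide base may deprotonate the benzylic position of the ortho-propyl group instead, or the ketene acetal may hydrolyse on isolation. Fallback, setting out from 6 and 5 and returning at 10, with the aroyl group introduced last so that no enol ester is exposed to strong base: 6 with TMSCl/Et3N should give benzyl 3-[(trimethylsilyl)oxy]but-2-enoate F3. LDA/TBSCl/DMPU at −78 °C should convert it into {[4-(benzyloxy)-4-[(tert-butyldimethylsilyl)oxy]buta-1,3-dien-2-yl]oxy}trimethylsilane F4. Acid 5 with cyanuric fluoride/pyridine should give 2,4-dimethoxy-6-propylbenzoyl fluoride F5. A catalytic anhydrous fluoride source (tetrabutylammonium difluorotriphenylsilicate, THF, −78 → 0 °C) should then cleave the less hindered trimethylsilyl enol ether selectively, and the enolate is O-acylated by F5 with regeneration of fluoride to give 10, which enters step 7.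

3. Step 4. The ambident enolate may be acylated at carbon, or slow acyl transfer from the hindered chloride may allow O→C acyl migration. Fallback, setting out from 5 and returning at 8, with no carbon nucleophile present: but-2-ynoic acid is benzylated as in step 6 to give benzyl but-2-ynoate F6. Gold(I)-catalysed anti hydro-acyloxylation of F6 with acid 5 (Ph3PAuCl/AgOTf cat., toluene, 60 °C) should place the carboxylate oxygen on the β-carbon and give 8 directly; its double-bond geometry is irrelevant for step 5.

**Further compounds**

F1 | step 7 | 2,4-dihydroxy-6-propylbenzoic acid | CCCc1cc(O)cc(O)c1C(=O)O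
F2 | step 7 | benzyl 2,4-dihydroxy-6-propylbenzoate | CCCc1cc(O)cc(O)c1C(=O)OCc1ccccc1
F3 | step 5 | benzyl 3-[(trimethylsilyl)oxy]but-2-enoate | CC(O[Si](C)(C)C)=CC(=O)OCc1ccccc1
F4 | step 5 | {[4-(benzyloxy)-4-[(tert-butyldimethylsilyl)oxy]buta-1,3-dien-2-yl]oxy}trimethylsilane | C=C(O[Si](C)(C)C)C=C(OCc1ccccc1)O[Si](C)(C)C(C)(C)C
F5 | step 5 | 2,4-dimethoxy-6-propylbenzoyl fluoride | CCCc1cc(OC)cc(OC)c1C(F)=O
F6 | step 4 | benzyl but-2-ynoate | CC#CC(=O)OCc1ccccc1
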